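**Plan**

- Retrosynthetic cuts, in order: the two benzyl ethers on ring B; the C2–O bond of ring A (back to C2–B); the C1–C6 and C2–C3 bonds of ring A together (retro pyrone Diels–Alder, CO2 put back); the enol ester C–O bond between the pyrone and the ring B acid.
- Enabling feature: C3, C4, C5 and C6 of ring A carry H, O-acyl, H and CH3, the substitution pattern of C3–C6 of 4-hydroxy-6-methyl-2-pyrone, so only C1 (CO2Me) and C2 (OH, masked as boron) must come from an alkyne.
- Forward order: ring B is taken intact from atraric acid (chlorination, benzylation, saponification, acid chloride) and esterified with the pyrone; ring A is then made last by cycloaddition with a borylated propiolate and loss of CO2; C–B oxidation and debenzylation finish the route.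
- Stereochemistry: the target has no stereocentre; the only selectivity to secure is the regiochemistry of the cycloaddition, which should follow from the polarisation of both partners.

Key step: step 7

Remark on the chemistry: ring A is the methyl benzoate ring (C1 CO2Me, C2 OH, C4 O-aroyl, C6 CH3) and ring B the chlorinated benzoyl ring; atraric acid, triacetic acid lactone, methyl propiolate and 2-isopropoxy-4,4,5,5-tetramethyl-1,3,2-dioxaborolane are taken to be purchasable.

**Route**

Step 1
Reactants: 1 atraric acid (methyl 2,4-dihydroxy-3,6-dimethylbenzoate)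
Product: 2 methyl 5-chloro-2,4-dihydroxy-3,6-dimethylbenzoate
Conditions: SO2Cl2 (1.05 equiv), CH2Cl2, 0 °C to rt
Reagents that add atoms: sulfuryl chloride, O=S(=O)(Cl)Cl
Why: Electrophilic aromatic chlorination can only take place at C5, the single unsubstituted ring position, which is ortho to the 4-hydroxyl and para to the 2-hydroxyl.

Step 2
Reactants: 2 methyl 5-chloro-2,4-dihydroxy-3,6-dimethylbenzoate
Product: 3 methyl 2,4-bis(benzyloxy)-5-chloro-3,6-dimethylbenzoate
Conditions: BnBr (2.5 equiv), K2CO3 (3 equiv), DMF, 60 °C
Reagents that add atoms: benzyl bromide, BrCc1ccccc1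
Why: Williamson ether synthesis in warm DMF should alkylate both the flanked 4-hydroxyl and the hydrogen-bonded 2-hydroxyl, and benzyl ethers are chosen because they tolerate hot hydroxide, acid chloride formation, 170 °C and perborate, whereas an acetal ether ortho to an acid chloride could cyclise onto it.

Step 3
Reactants: 3 methyl 2,4-bis(benzyloxy)-5-chloro-3,6-dimethylbenzoate
Product: 4 2,4-bis(benzyloxy)-5-chloro-3,6-dimethylbenzoic acid
Conditions: KOH, DMSO/H2O, 90 °C; then 1 M HCl
Reagents that add atoms: potassium hydroxide, [K+].[OH-]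
Why: Saponification of a doubly ortho-substituted methyl benzoate is slow in aqueous alcohol but should proceed with poorly solvated hydroxide in hot aqueous DMSO, to which the benzyl ethers and the unactivated aryl chloride are inert.

Step 4
Reactants: 4 2,4-bis(benzyloxy)-5-chloro-3,6-dimethylbenzoic acid
Product: 5 2,4-bis(benzyloxy)-5-chloro-3,6-dimethylbenzoyl chloride
Conditions: (COCl)2, cat. DMF, CH2Cl2, 0 °C to rt; evaporate, use crude
Reagents that add atoms: oxalyl chloride, O=C(Cl)C(=O)Cl
Why: Acid chloride formation through the chloroiminium (Vilsmeier) intermediate is mild, the fully substituted ring offers no site for formylation, and the benzyl ethers withstand the HCl formed.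

Step 5
Reactants: 5 2,4-bis(benzyloxy)-5-chloro-3,6-dimethylbenzoyl chloride; 6 triacetic acid lactone (4-hydroxy-6-methyl-2H-pyran-2-one)
Product: 7 6-methyl-2-oxo-2H-pyran-4-yl 2,4-bis(benzyloxy)-5-chloro-3,6-dimethylbenzoate
Conditions: Et3N, CH2Cl2, 0 °C to rt
Reagents that add atoms: none
Why: O-acylation of the acidic 4-hydroxyl of the pyrone by an acid chloride and a tertiary amine is the standard entry to 4-acyloxy-2-pyrones, and DMAP is left out so that the acyl group is not carried on to C3.

Step 6
Reactants: 8 methyl propiolate; 9 2-isopropoxy-4,4,5,5-tetramethyl-1,3,2-dioxaborolane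
Product: 12 methyl 3-(4,4,5,5-tetramethyl-1,3,2-dioxaborolan-2-yl)prop-2-ynoate, via methyl 3-lithioprop-2-ynoate 10 (not isolated), via lithium alkynyl(isopropoxy)borate 11 (not isolated)
Conditions: n-BuLi, THF, −78 °C; then 9, −78 °C; then HCl in Et2O, −78 °C to rt; filter, bulb-to-bulb distillation under argon
Reagents that add atoms: none
Why: Borylation of a lithium acetylide with an isopropoxy pinacolborane followed by protonolysis of the ate complex with anhydrous HCl is the standard preparation of alkynyl pinacol boronates, and holding −78 °C throughout keeps the lithiated propiolate from self-condensing.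

Step 7
Reactants: 7 6-methyl-2-oxo-2H-pyran-4-yl 2,4-bis(benzyloxy)-5-chloro-3,6-dimethylbenzoate; 12 methyl 3-(4,4,5,5-tetramethyl-1,3,2-dioxaborolan-2-yl)prop-2-ynoate
Product: 14 methyl 4-{[2,4-bis(benzyloxy)-5-chloro-3,6-dimethylbenzoyl]oxy}-2-methyl-6-(4,4,5,5-tetramethyl-1,3,2-dioxaborolan-2-yl)benzoate, via bicyclic lactone adduct 13 (not isolated)
Conditions: 12 (3 equiv), 1,2-dichlorobenzene, 170 °C, sealed tube, argon
Reagents that add atoms: none
Why: The pyrone acts as the diene through C3 and C6 in a thermal, concerted but asynchronous [4+2] cycloaddition with the alkyne to give the 2-oxabicyclo[2.2.2]octadienone 13, which loses CO2 by retro-[4+2] at the same temperature and becomes aromatic. The closest known reaction type is the cycloaddition of 2-pyrones with alkynyl pinacol boronates with extrusion of CO2 to give arylboronates, alongside the long-known pyrone and propiolate benzannulation. Ring A is closed by this intermolecular cycloaddition, in which both new ring bonds (C2–C3 and C1–C6 of ring A) form in one operation, not by cyclisation of a chain. No stereocentre has to be controlled, since the two bridgehead centres of racemic 13 vanish on aromatisation. The selectivity needed is regiochemical: pyrone C3, the beta carbon of the enol ester and the diene terminus with the larger HOMO coefficient, should bond to the boron-bearing alkyne carbon, which is the beta carbon of the ynoate with the larger LUMO coefficient, and this also places the bulky boronate next to C3–H and away from the C6 methyl. The doubly ortho-substituted aroyl ester, the benzyl ethers and the aryl chloride should be inert under these neutral thermal conditions.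

Step 8
Reactants: 14 methyl 4-{[2,4-bis(benzyloxy)-5-chloro-3,6-dimethylbenzoyl]oxy}-2-methyl-6-(4,4,5,5-tetramethyl-1,3,2-dioxaborolan-2-yl)benzoate
Product: 15 methyl 4-{[2,4-bis(benzyloxy)-5-chloro-3,6-dimethylbenzoyl]oxy}-2-hydroxy-6-methylbenzoate
Conditions: NaBO3·4H2O, THF/H2O, rt
Reagents that add atoms: sodium perborate tetrahydrate, O.O.O.O.[Na+].[O-]OB=O
Why: Perborate oxidation of an arylboronate to the phenol (aryl migration from boron to oxygen) runs at room temperature under weakly basic conditions that should leave the methyl ester and the sterically shielded depside ester untouched.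

Step 9
Reactants: 15 methyl 4-{[2,4-bis(benzyloxy)-5-chloro-3,6-dimethylbenzoyl]oxy}-2-hydroxy-6-methylbenzoate
Product: 16 methyl 4-[(5-chloro-2,4-dihydroxy-3,6-dimethylbenzoyl)oxy]-2-hydroxy-6-methylbenzoate (target)
Conditions: BCl3 (4 equiv), pentamethylbenzene (6 equiv), CH2Cl2, −78 °C; then MeOH, aqueous work-up
Reagents that add atoms: none
Why: Lewis acid debenzylation with a cation scavenger cleaves aryl benzyl ethers at −78 °C, the benzyl cation being taken up by pentamethylbenzene in a Friedel–Crafts reaction instead of by ring A, and it spares the aryl chloride, the methyl ester and the hindered aryl ester.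

**Compound list**

1 | atraric acid (methyl 2,4-dihydroxy-3,6-dimethylbenzoate) | COC(=O)c1c(C)cc(O)c(C)c1O | starting material
2 | methyl 5-chloro-2,4-dihydroxy-3,6-dimethylbenzoate | COC(=O)c1c(C)c(Cl)c(O)c(C)c1O | intermediate
3 | methyl 2,4-bis(benzyloxy)-5-chloro-3,6-dimethylbenzoate | COC(=O)c1c(C)c(Cl)c(OCc2ccccc2)c(C)c1OCc1ccccc1 | intermediate
4 | 2,4-bis(benzyloxy)-5-chloro-3,6-dimethylbenzoic acid | OC(=O)c1c(C)c(Cl)c(OCc2ccccc2)c(C)c1OCc1ccccc1 | intermediate
5 | 2,4-bis(benzyloxy)-5-chloro-3,6-dimethylbenzoyl chloride | ClC(=O)c1c(C)c(Cl)c(OCc2ccccc2)c(C)c1OCc1ccccc1 | intermediate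
6 | triacetic acid lactone (4-hydroxy-6-methyl-2H-pyran-2-one) | CC1=CC(O)=CC(=O)O1 | starting material
7 | 6-methyl-2-oxo-2H-pyran-4-yl 2,4-bis(benzyloxy)-5-chloro-3,6-dimethylbenzoate | CC1=CC(OC(=O)c2c(C)c(Cl)c(OCc3ccccc3)c(C)c2OCc2ccccc2)=CC(=O)O1 | intermediate
8 | methyl propiolate | C#CC(=O)OC | starting material
9 | 2-isopropoxy-4,4,5,5-tetramethyl-1,3,2-dioxaborolane | CC(C)OB1OC(C)(C)C(C)(C)O1 | starting material
10 | methyl 3-lithioprop-2-ynoate | [Li]C#CC(=O)OC | intermediate
11 | lithium (3-methoxy-3-oxoprop-1-yn-1-yl)(propan-2-yloxy)(pinacolato)borate | [Li+].COC(=O)C#C[B-]1(OC(C)C)OC(C)(C)C(C)(C)O1 | intermediate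
12 | methyl 3-(4,4,5,5-tetramethyl-1,3,2-dioxaborolan-2-yl)prop-2-ynoate | COC(=O)C#CB1OC(C)(C)C(C)(C)O1 | intermediate
13 | methyl 8-{[2,4-bis(benzyloxy)-5-chloro-3,6-dimethylbenzoyl]oxy}-1-methyl-3-oxo-5-(4,4,5,5-tetramethyl-1,3,2-dioxaborolan-2-yl)-2-oxabicyclo[2.2.2]octa-5,7-diene-6-carboxylate (racemic, transient) | CC12OC(=O)C(C(OC(=O)c3c(C)c(Cl)c(OCc4ccccc4)c(C)c3OCc3ccccc3)=C1)C(B1OC(C)(C)C(C)(C)O1)=C2C(=O)OC | intermediate
14 | methyl 4-{[2,4-bis(benzyloxy)-5-chloro-3,6-dimethylbenzoyl]oxy}-2-methyl-6-(4,4,5,5-tetramethyl-1,3,2-dioxaborolan-2-yl)benzoate | COC(=O)c1c(C)cc(OC(=O)c2c(C)c(Cl)c(OCc3ccccc3)c(C)c2OCc2ccccc2)cc1B1OC(C)(C)C(C)(C)O1 | intermediate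
15 | methyl 4-{[2,4-bis(benzyloxy)-5-chloro-3,6-dimethylbenzoyl]oxy}-2-hydroxy-6-methylbenzoate | COC(=O)c1c(C)cc(OC(=O)c2c(C)c(Cl)c(OCc3ccccc3)c(C)c2OCc2ccccc2)cc1O | intermediate
16 | methyl 4-[(5-chloro-2,4-dihydroxy-3,6-dimethylbenzoyl)oxy]-2-hydroxy-6-methylbenzoate | COC(=O)c1c(C)cc(OC(=O)c2c(C)c(Cl)c(O)c(C)c2O)cc1O | target

**Count**

Total steps: 9. Longest linear sequence: 8 steps (steps 1, 2, 3, 4, 5, 7, 8, 9); step 6 is a one-step side branch that joins at step 7.

**Steps most likely to fail**

1. Step 7. The cycloaddition may give mixed regiochemistry, or the acceptor-substituted alkynylboronate may oligomerise or lose boron at 170 °C before the moderately reactive diene consumes it. The fallback uses known depside chemistry and sets out from acid chloride 5. With Et3N in CH2Cl2 at 0 °C, 5 should acylate the free 4-hydroxyl of purchased methyl orsellinate (methyl 2,4-dihydroxy-6-methylbenzoate, COC(=O)c1c(C)cc(O)cc1O), whose 2-hydroxyl is hydrogen-bonded to the ester and far less nucleophilic. This gives phenol 15 directly, where the route is rejoined before step 9. The fallback makes no new compound (F0).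

2. Step 6. The lithiated propiolate may decompose on warming, and the electron-poor alkynyl pinacol boronate may hydrolyse or lose boron during isolation. The fallback sets out from 8. It is lithiated to 10 as before, trapped with trimethyl borate and treated with aqueous KHF2 to give potassium trifluoro(3-methoxy-3-oxoprop-1-yn-1-yl)borate F1, a salt that can be crystallised and stored. Shortly before the cycloaddition, F1 is treated with chlorotrimethylsilane and pinacol in MeCN, filtered and concentrated, which should release 12 for direct use in step 7. The route is rejoined at 12.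

3. Step 5. Acyl transfer at the doubly ortho-substituted carbonyl may be slow, the ambident pyrone anion may be acylated at C3, and the activated enol ester may be lost on purification. The fallback sets out from acid 4. Cyanuric fluoride and pyridine in CH2Cl2 should convert it to 2,4-bis(benzyloxy)-5-chloro-3,6-dimethylbenzoyl fluoride F2, whose small leaving group makes it far less sensitive to steric hindrance than the chloride. F2 is then combined with 6 and Cs2CO3 in MeCN at rt to give 7, where the route is rejoined.

**Further compounds**

F0 | step 7 | none | none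
F1 | step 6 | potassium trifluoro(3-methoxy-3-oxoprop-1-yn-1-yl)borate | [K+].COC(=O)C#C[B-](F)(F)F
F2 | step 5 | 2,4-bis(benzyloxy)-5-chloro-3,6-dimethylbenzoyl fluoride | FC(=O)c1c(C)c(Cl)c(OCc2ccccc2)c(C)c1OCc1ccccc1
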